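**Plan** (labdane numbering throughout)

- Retrosynthesis: the C15 acid, C8=C17 and the C4 methyl/carboxyl pair are taken back to a 17,18,19-trinor core with oxygen at C4 and C8. C4 and C8 are 1,5-related through C5–C6–C7, so ring B is cut at C5–C6 (retro-Michael), then C8–C7 (vinyl addition), then C9–C10 (retro conjugate addition to a ring A enone).
- Forward: (R)-linalool gives an alkyne carrying C8, C9 and C11–C16; its α-alkenylalane adds to 3-methylcyclohexenone (C1–C5, C10, C20). C6/C7 come from a vinyl Grignard reagent, and the C4 enol silane then closes ring B through C5 onto the C8 vinyl ketone.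
- Silyl transfer in that ring closure leaves C8 masked as an enol silane and C4 a free ketone. C4 is then homologated (triflate, carbonylation, reductive methylation) before C8 is unmasked and methylenated.
- Stereochemistry: C13 from linalool (chiral pool); C10 from the chiral copper catalyst; C5 and C9 by equilibration next to the C4 and C8 ketones (trans-decalin, equatorial side chain); C4 by equatorial methylation of the ester enolate, anti to the axial C10 methyl.

Key step: step 10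

Remark: C9 is formed unselectively in step 6 and carried as an epimer mixture (no C9 descriptor in the SMILES of 12 to 23) until step 14. TBS = tert-butyldimethylsilyl, TES = triethylsilyl, TMSE = 2-(trimethylsilyl)ethyl, Tf = trifluoromethanesulfonyl.

Step 1
Reactants: 1 (R)-(−)-linalool
Product: 3 (3R)-3,7-dimethyloct-6-ene-1,3-diol, via alkylborane 2 (not isolated)
Conditions: 9-BBN (2.2 equiv), THF, 0 °C to rt; then NaOH aq, H2O2, 0 °C
Reagents that add atoms: hydrogen peroxide, OO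
Why: Anti-Markovnikov hydroboration–oxidation with the bulky 9-BBN should take the monosubstituted vinyl group and spare the trisubstituted alkene, and the C13 carbinol centre from the chiral pool is not touched.

Step 2
Reactants: 3 (3R)-3,7-dimethyloct-6-ene-1,3-diol
Product: 4 (3R)-1,3-bis(TBS-oxy)-3,7-dimethyloct-6-ene
Conditions: TBSOTf (2.5 equiv), 2,6-lutidine, CH2Cl2, 0 °C to rt
Reagents that add atoms: tert-butyldimethylsilyl triflate, CC(C)(C)[Si](C)(C)OS(=O)(=O)C(F)(F)F
Why: Silyl triflate silylation should protect the primary and the tertiary hydroxyl in one operation as ethers that survive the organoaluminium, Grignard, dissolving-metal and ylide steps.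

Step 3
Reactants: 4 (3R)-1,3-bis(TBS-oxy)-3,7-dimethyloct-6-ene
Product: 6 (4R)-4,6-bis(TBS-oxy)-4-methylhexanal, via ozonide 5 (not isolated)
Conditions: O3, CH2Cl2, −78 °C; then PPh3, −78 °C to rt
Reagents that add atoms: ozone, [O-][O+]=O
Why: Ozonolysis with reductive work-up cleaves the only alkene and gives the aldehyde whose carbonyl carbon becomes C9.

Step 4
Reactants: 6 (4R)-4,6-bis(TBS-oxy)-4-methylhexanal
Product: 7 (5R)-5,7-bis(TBS-oxy)-5-methylhept-1-yne
Conditions: dimethyl (1-diazo-2-oxopropyl)phosphonate, K2CO3, MeOH, rt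
Reagents that add atoms: dimethyl (1-diazo-2-oxopropyl)phosphonate, COP(=O)(OC)C(=[N+]=[N-])C(C)=O
Why: Seyferth–Gilbert homologation in the Ohira–Bestmann variant should convert the aldehyde, which has no α-stereocentre, into the terminal alkyne and add the carbon that becomes C8.

Step 5
Reactants: 7 (5R)-5,7-bis(TBS-oxy)-5-methylhept-1-yne; 8 3-methylcyclohex-2-en-1-one
Product: 11 (3S)-1-(TBS-oxy)-3-methyl-3-[(5R)-5,7-bis(TBS-oxy)-5-methylhept-1-en-2-yl]cyclohex-1-ene, via alkenylalane 9 (not isolated), via aluminium enolate 10 (not isolated)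
Conditions: 7, DIBAL-H (1.3 equiv), NiCl2(dppp) (3 mol%), THF, rt; then 8, Cu(OTf)2 (5 mol%), chiral sulfonate-bearing imidazolinium salt (NHC precursor, 6 mol%), THF, −30 °C; then TBSOTf, −30 to 0 °C
Reagents that add atoms: tert-butyldimethylsilyl triflate, CC(C)(C)[Si](C)(C)OS(=O)(=O)C(F)(F)F
Why: Nickel-catalysed α-selective hydroalumination should give the 1,1-disubstituted alkenylalane, whose copper-catalysed asymmetric conjugate addition to the β-methyl enone (ligand enantiomer chosen to give S at C10) forms the quaternary centre, and the aluminium enolate is O-silylated so that the enol double bond is fixed at C4=C5.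

Step 6
Reactants: 11 silyl enol ether
Product: 13 (5R)-5,7-bis(TBS-oxy)-5-methyl-2-[3-(TBS-oxy)-1-methylcyclohex-2-en-1-yl]heptan-1-ol (quaternary centre as in 11; C9 epimers), via alkylborane 12 (not isolated)
Conditions: 9-BBN (1.5 equiv), THF, 0 to 40 °C; then NaHCO3 aq, H2O2, 0 °C
Reagents that add atoms: hydrogen peroxide, OO
Why: Hydroboration–oxidation should place boron on the terminal C8 of the 1,1-disubstituted alkene in preference to the hindered trisubstituted silyl enol ether, and the new C9 centre, formed as a mixture, is set later in step 14.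

Step 7
Reactants: 13 primary alcohol
Product: 14 (5R)-5,7-bis(TBS-oxy)-5-methyl-2-[3-(TBS-oxy)-1-methylcyclohex-2-en-1-yl]heptanal (C9 epimers)
Conditions: Dess–Martin periodinane, NaHCO3, CH2Cl2, 0 °C
Reagents that add atoms: none
Why: Buffered Dess–Martin oxidation should give the C8 aldehyde without hydrolysing the silyl enol ether.

Step 8
Reactants: 14 aldehyde
Product: 15 (7R)-7,9-bis(TBS-oxy)-7-methyl-4-[3-(TBS-oxy)-1-methylcyclohex-2-en-1-yl]non-1-en-3-ol (C8 and C9 epimers)
Conditions: vinylmagnesium bromide (1.5 equiv), THF, −78 °C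
Reagents that add atoms: vinylmagnesium bromide, C=C[Mg]Br
Why: Grignard 1,2-addition brings in C7 and C6, and the carbinol configuration is irrelevant because C8 is oxidised in the next step.

Step 9
Reactants: 15 allylic alcohol
Product: 16 (7R)-7,9-bis(TBS-oxy)-7-methyl-4-[3-(TBS-oxy)-1-methylcyclohex-2-en-1-yl]non-1-en-3-one (C9 epimers)
Conditions: Dess–Martin periodinane, NaHCO3, CH2Cl2, 0 °C; used at once
Reagents that add atoms: none
Why: Dess–Martin oxidation of the allylic alcohol should give the vinyl ketone, the Michael acceptor whose β-carbon is C6.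

Step 10
Reactants: 16 vinyl ketone
Product: 18 (13R)-8,13,15-tris(TBS-oxy)-17,18,19-trinorlabd-7-en-4-one (5α-H; 10β-methyl; C9 epimers), via cis-fused enol silane 17 (not isolated)
Conditions: TBSOTf (10 mol%), CH2Cl2 (0.01 M), −78 to −40 °C; then DBU (0.5 equiv), −40 °C to rt
Reagents that add atoms: none
Why: The silyl triflate activates the s-trans vinyl ketone and the C4 silyl enol ether attacks C6 through C5, the silyl group moving to the C8 oxygen so that the triflate turns over; this is an intramolecular Mukaiyama–Michael addition, the ring-closing half of a stepwise double-Michael (Diels–Alder-type) annulation. Ring B closes in a 6-(enolexo)-endo-trig mode, made possible by the 1,5-relationship of the C4 and C8 carbonyl carbons across C5–C6–C7. C5 is expected to form first by axial attack on ring A anti to the pseudoaxial C10 methyl (cis-fused 17); because C5 is α to the free C4 ketone, DBU should then equilibrate it to the more stable trans-fused 18, in which the axial C10 methyl meets no syn-axial hydrogen at C4 or C8. The step needs ring closure to win over oligomerisation of the vinyl ketone (high dilution, low temperature) and needs the two carbonyls to emerge distinguishable, which the silyl transfer secures: C8 stays an enol silane, C4 is a ketone. C9 remains an epimer mixture, and both epimers are expected to favour the trans ring fusion.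

Step 11
Reactants: 18 keto enol silane
Product: 19 (13R)-8,13,15-tris(TBS-oxy)-17,18,19-trinorlabda-3,7-dien-4-yl triflate (C9 epimers)
Conditions: KHMDS (1.1 equiv), THF, −78 °C; then PhNTf2, −78 to 0 °C
Reagents that add atoms: N-phenylbis(trifluoromethanesulfonimide), O=S(=O)(N(c1ccccc1)S(=O)(=O)C(F)(F)F)C(F)(F)F
Why: Kinetic deprotonation should occur at the C3 methylene and not at the hindered ring-fusion C5–H, so that enolate triflation gives the C3=C4 enol triflate and leaves the C5 configuration fixed.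

Step 12
Reactants: 19 enol triflate
Product: 20 TMSE (13R)-8,13,15-tris(TBS-oxy)-17,18-dinorlabda-3,7-dien-19-oate (C9 epimers)
Conditions: Pd(OAc)2 (5 mol%), PPh3 (10 mol%), CO (1 atm), 2-(trimethylsilyl)ethanol, Et3N, DMF, 60 °C
Reagents that add atoms: carbon monoxide, [C-]#[O+]; 2-(trimethylsilyl)ethanol, C[Si](C)(C)CCO
Why: Palladium-catalysed alkoxycarbonylation of the enol triflate installs C19 as an unsaturated ester that can later be cleaved by fluoride despite its hindered position.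

Step 13
Reactants: 20 unsaturated ester
Product: 22 TMSE (13R)-8,13,15-tris(TBS-oxy)-17-norlabd-7-en-19-oate (4α-methyl; 4β-ester; C9 epimers), via lithium enolate 21 (not isolated)
Conditions: Li (2.5 equiv), NH3(l)/THF, t-BuOH (1.0 equiv), −78 °C; isoprene; then MeI, −78 to −33 °C
Reagents that add atoms: iodomethane, CI
Why: Birch-type reductive alkylation should reduce the enoate to the exocyclic ester enolate, which iodomethane attacks from the equatorial α face, away from the syn-axial C10 methyl, giving the axial C19 ester and the equatorial C18 methyl, while the silyl enol ether is inert to the dissolving metal.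

Step 14
Reactants: 22 C4-methylated ester
Product: 24 TMSE (13R)-13,15-bis(TBS-oxy)-8-oxo-17-norlabdan-19-oate (9α-H; side chain equatorial), via ketone epimer mixture 23 (not isolated)
Conditions: K2CO3, MeOH/THF, rt to 40 °C
Reagents that add atoms: none
Why: Methanolysis cleaves the enol silane (enolate leaving group) but not the alkyl silyl ethers or the neopentyl-type ester, and base equilibration α to the C8 ketone should converge both C9 epimers on the equatorial side chain.

Step 15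
Reactants: 24 ketone
Product: 25 TMSE (13R)-13,15-bis(TBS-oxy)labd-8(17)-en-19-oate
Conditions: Ph3PCH3Br, KOtBu, toluene, 80 °C
Reagents that add atoms: methyltriphenylphosphonium bromide, C[P+](c1ccccc1)(c1ccccc1)c1ccccc1.[Br-]
Why: Wittig methylenation of the C8 ketone installs C17, and C9 is already in its thermodynamic configuration so the basic ylide cannot erode it.

Step 16
Reactants: 25 protected labdenoate
Product: 26 (13R)-13,15-dihydroxylabd-8(17)-en-19-oic acid
Conditions: TBAF (6 equiv), THF, 50 °C; NH4Cl aq work-up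
Reagents that add atoms: none
Why: Fluoride removes both silyl ethers and the TMSE ester (attack at silicon, then loss of ethene), so the hindered axial ester needs no hydrolysis at the carbonyl.

Step 17
Reactants: 26 dihydroxy acid
Product: 28 (13R)-13-hydroxylabd-8(17)-ene-15,19-dioic acid, via hydroxy aldehyde 27 (not isolated)
Conditions: TEMPO (0.2 equiv), PhI(OAc)2 (2.5 equiv), MeCN/pH 7 buffer, rt
Reagents that add atoms: water, O
Why: Oxoammonium (TEMPO) oxidation takes the primary alcohol through the aldehyde hydrate to the acid and cannot oxidise the tertiary C13 alcohol or the exocyclic alkene.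

**Compound list**

1 | (R)-(−)-linalool, (3R)-3,7-dimethylocta-1,6-dien-3-ol | CC(C)=CCC[C@@](C)(O)C=C | starting material
2 | B-[(3S)-3-hydroxy-3,7-dimethyloct-6-enyl]-9-borabicyclo[3.3.1]nonane | CC(C)=CCC[C@@](C)(O)CCB1C2CCCC1CCC2 | intermediate
3 | (3R)-3,7-dimethyloct-6-ene-1,3-diol | CC(C)=CCC[C@@](C)(O)CCO | intermediate
4 | (3R)-1,3-bis(TBS-oxy)-3,7-dimethyloct-6-ene | CC(C)=CCC[C@@](C)(O[Si](C)(C)C(C)(C)C)CCO[Si](C)(C)C(C)(C)C | intermediate
5 | ozonide of 4 (3,3-dimethyl-1,2,4-trioxolane) | CC1(C)OOC(CC[C@@](C)(O[Si](C)(C)C(C)(C)C)CCO[Si](C)(C)C(C)(C)C)O1 | intermediate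
6 | (4R)-4,6-bis(TBS-oxy)-4-methylhexanal | O=CCC[C@@](C)(O[Si](C)(C)C(C)(C)C)CCO[Si](C)(C)C(C)(C)C | intermediate
7 | (5R)-5,7-bis(TBS-oxy)-5-methylhept-1-yne | C#CCC[C@@](C)(O[Si](C)(C)C(C)(C)C)CCO[Si](C)(C)C(C)(C)C | intermediate
8 | 3-methylcyclohex-2-en-1-one | CC1=CC(=O)CCC1 | starting material
9 | diisobutyl[(5R)-5,7-bis(TBS-oxy)-5-methylhept-1-en-2-yl]aluminium | C=C(CC[C@@](C)(O[Si](C)(C)C(C)(C)C)CCO[Si](C)(C)C(C)(C)C)[Al](CC(C)C)CC(C)C | intermediate
10 | diisobutylaluminium enolate of the conjugate adduct (Al–O at C4; C4=C5; 10S) | C=C(CC[C@@](C)(O[Si](C)(C)C(C)(C)C)CCO[Si](C)(C)C(C)(C)C)[C@@]1(C)CCCC(O[Al](CC(C)C)CC(C)C)=C1 | intermediate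
11 | (3S)-1-(TBS-oxy)-3-methyl-3-[(5R)-5,7-bis(TBS-oxy)-5-methylhept-1-en-2-yl]cyclohex-1-ene | C=C(CC[C@@](C)(O[Si](C)(C)C(C)(C)C)CCO[Si](C)(C)C(C)(C)C)[C@@]1(C)CCCC(O[Si](C)(C)C(C)(C)C)=C1 | intermediate
12 | B-alkyl-9-BBN at C8 of 11 (C9 epimers) | C(B1C2CCCC1CCC2)C(CC[C@@](C)(O[Si](C)(C)C(C)(C)C)CCO[Si](C)(C)C(C)(C)C)[C@@]1(C)CCCC(O[Si](C)(C)C(C)(C)C)=C1 | intermediate
13 | (5R)-5,7-bis(TBS-oxy)-5-methyl-2-[3-(TBS-oxy)-1-methylcyclohex-2-en-1-yl]heptan-1-ol (C9 epimers) | OCC(CC[C@@](C)(O[Si](C)(C)C(C)(C)C)CCO[Si](C)(C)C(C)(C)C)[C@@]1(C)CCCC(O[Si](C)(C)C(C)(C)C)=C1 | intermediate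
14 | (5R)-5,7-bis(TBS-oxy)-5-methyl-2-[3-(TBS-oxy)-1-methylcyclohex-2-en-1-yl]heptanal (C9 epimers) | O=CC(CC[C@@](C)(O[Si](C)(C)C(C)(C)C)CCO[Si](C)(C)C(C)(C)C)[C@@]1(C)CCCC(O[Si](C)(C)C(C)(C)C)=C1 | intermediate
15 | (7R)-7,9-bis(TBS-oxy)-7-methyl-4-[3-(TBS-oxy)-1-methylcyclohex-2-en-1-yl]non-1-en-3-ol (C8 and C9 epimers) | C=CC(O)C(CC[C@@](C)(O[Si](C)(C)C(C)(C)C)CCO[Si](C)(C)C(C)(C)C)[C@@]1(C)CCCC(O[Si](C)(C)C(C)(C)C)=C1 | intermediate
16 | (7R)-7,9-bis(TBS-oxy)-7-methyl-4-[3-(TBS-oxy)-1-methylcyclohex-2-en-1-yl]non-1-en-3-one (C9 epimers) | C=CC(=O)C(CC[C@@](C)(O[Si](C)(C)C(C)(C)C)CCO[Si](C)(C)C(C)(C)C)[C@@]1(C)CCCC(O[Si](C)(C)C(C)(C)C)=C1 | intermediate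
17 | cis-fused (5β-H) isomer of 18 | CC(C)(C)[Si](C)(C)OC1=CC[C@H]2[C@](C)(CCCC2=O)C1CC[C@@](C)(O[Si](C)(C)C(C)(C)C)CCO[Si](C)(C)C(C)(C)C | intermediate
18 | (13R)-8,13,15-tris(TBS-oxy)-17,18,19-trinorlabd-7-en-4-one (5α-H; C9 epimers) | CC(C)(C)[Si](C)(C)OC1=CC[C@@H]2[C@](C)(CCCC2=O)C1CC[C@@](C)(O[Si](C)(C)C(C)(C)C)CCO[Si](C)(C)C(C)(C)C | intermediate
19 | (13R)-8,13,15-tris(TBS-oxy)-17,18,19-trinorlabda-3,7-dien-4-yl triflate (C9 epimers) | CC(C)(C)[Si](C)(C)OC1=CC[C@@H]2[C@](C)(CCC=C2OS(=O)(=O)C(F)(F)F)C1CC[C@@](C)(O[Si](C)(C)C(C)(C)C)CCO[Si](C)(C)C(C)(C)C | intermediate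
20 | TMSE (13R)-8,13,15-tris(TBS-oxy)-17,18-dinorlabda-3,7-dien-19-oate (C9 epimers) | CC(C)(C)[Si](C)(C)OC1=CC[C@@H]2[C@](C)(CCC=C2C(=O)OCC[Si](C)(C)C)C1CC[C@@](C)(O[Si](C)(C)C(C)(C)C)CCO[Si](C)(C)C(C)(C)C | intermediate
21 | lithium ester enolate (C4=C19) from 20 | CC(C)(C)[Si](C)(C)OC1=CC[C@@H]2[C@](C)(CCCC2=C(O[Li])OCC[Si](C)(C)C)C1CC[C@@](C)(O[Si](C)(C)C(C)(C)C)CCO[Si](C)(C)C(C)(C)C | intermediate
22 | TMSE (13R)-8,13,15-tris(TBS-oxy)-17-norlabd-7-en-19-oate (4α-methyl; C9 epimers) | CC(C)(C)[Si](C)(C)OC1=CC[C@@H]2[C@](C)(CCC[C@]2(C)C(=O)OCC[Si](C)(C)C)C1CC[C@@](C)(O[Si](C)(C)C(C)(C)C)CCO[Si](C)(C)C(C)(C)C | intermediate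
23 | TMSE (13R)-13,15-bis(TBS-oxy)-8-oxo-17-norlabdan-19-oate as C9 epimer mixture | O=C1CC[C@@H]2[C@](C)(CCC[C@]2(C)C(=O)OCC[Si](C)(C)C)C1CC[C@@](C)(O[Si](C)(C)C(C)(C)C)CCO[Si](C)(C)C(C)(C)C | intermediate
24 | TMSE (13R)-13,15-bis(TBS-oxy)-8-oxo-17-norlabdan-19-oate (9α-H) | O=C1CC[C@@H]2[C@](C)(CCC[C@]2(C)C(=O)OCC[Si](C)(C)C)[C@H]1CC[C@@](C)(O[Si](C)(C)C(C)(C)C)CCO[Si](C)(C)C(C)(C)C | intermediate
25 | TMSE (13R)-13,15-bis(TBS-oxy)labd-8(17)-en-19-oate | C=C1CC[C@@H]2[C@](C)(CCC[C@]2(C)C(=O)OCC[Si](C)(C)C)[C@H]1CC[C@@](C)(O[Si](C)(C)C(C)(C)C)CCO[Si](C)(C)C(C)(C)C | intermediate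
26 | (13R)-13,15-dihydroxylabd-8(17)-en-19-oic acid | C=C1CC[C@@H]2[C@](C)(CCC[C@]2(C)C(=O)O)[C@H]1CC[C@@](C)(O)CCO | intermediate
27 | (13R)-13-hydroxy-15-oxolabd-8(17)-en-19-oic acid | C=C1CC[C@@H]2[C@](C)(CCC[C@]2(C)C(=O)O)[C@H]1CC[C@@](C)(O)CC=O | intermediate
28 | (13R)-13-hydroxylabd-8(17)-ene-15,19-dioic acid | C=C1CC[C@@H]2[C@](C)(CCC[C@]2(C)C(=O)O)[C@H]1CC[C@@](C)(O)CC(=O)O | target

Total step count: 17. Longest linear sequence: 17 steps (1 to 28; enone 8 enters at step 5).

**Steps most likely to fail**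

Step 5. The hydroalumination may lose its α-selectivity, or the bulky alkenylalane may add with weak facial control. The fallback makes the C10–C20 bond, not the C10–C9 bond, in the asymmetric step. It sets out from 7, which with B-iodo-9-BBN and then acetic acid should give the 2-iodoalkene (5R)-5,7-bis(TBS-oxy)-2-iodo-5-methylhept-1-ene F1. Iodine–lithium exchange (t-BuLi, Et2O, −78 °C), addition to 3-ethoxycyclohex-2-en-1-one and dilute acid (Stork–Danheiser transposition) should give the dienone 3-[(5R)-5,7-bis(TBS-oxy)-5-methylhept-1-en-2-yl]cyclohex-2-en-1-one F2. Copper-catalysed asymmetric 1,4-addition of Me3Al (monovalent copper thiophene-2-carboxylate, chiral phosphoramidite ligand, Et2O, −30 °C) followed by a TBSOTf quench comes back to the route at 11.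

Step 10. The vinyl ketone may oligomerise, or the enol silane may be lost before ring closure, which would also lose the distinction between C4 and C8. The fallback closes the same C5–C6 bond by enolate alkylation and sets out from 15.
- TESCl and imidazole should give the triethylsilyl ether of 15 F3.
- 9-BBN then H2O2 on the vinyl group should give the primary C6 alcohol F4.
- I2, PPh3 and imidazole should give the C6 iodide F5.
- t-BuOK in t-BuOH/THF cleaves the enol silane and equilibrates the enolates; only the C5 enolate can close a six-membered ring (6-exo-tet), so this should give the trans-fused (13R)-8-(TES-oxy)-13,15-bis(TBS-oxy)-17,18,19-trinorlabdan-4-one F6.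
- F6 is taken through the conditions of steps 11 to 13: the enol triflate F7, the TMSE dienoate analogue F8 and the C4-methylated ester F9.
- PPTS in MeOH should free the 8-hydroxy ester F10; Dess–Martin oxidation gives 23, and the K2CO3/MeOH equilibration of step 14 comes back to the route at 24.

Step 13. Over-reduction, or protonation in place of methylation, may occur under dissolving-metal conditions. The fallback separates reduction and alkylation and sets out from 20. Conjugate reduction with Stryker's reagent, [(Ph3P)CuH]6, in benzene should give the saturated ester TMSE (13R)-8,13,15-tris(TBS-oxy)-17,18-dinorlabd-7-en-19-oate F11 (C4 epimers). LDA (THF, −78 °C) then MeI alkylates the same ester enolate from the α face and comes back to the route at 22.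

**Further compounds**

F1 | step 5 | (5R)-5,7-bis(TBS-oxy)-2-iodo-5-methylhept-1-ene | C=C(I)CC[C@@](C)(O[Si](C)(C)C(C)(C)C)CCO[Si](C)(C)C(C)(C)C
F2 | step 5 | 3-[(5R)-5,7-bis(TBS-oxy)-5-methylhept-1-en-2-yl]cyclohex-2-en-1-one | C=C(CC[C@@](C)(O[Si](C)(C)C(C)(C)C)CCO[Si](C)(C)C(C)(C)C)C1=CC(=O)CCC1
F3 | step 10 | triethylsilyl ether of 15 | C=CC(O[Si](CC)(CC)CC)C(CC[C@@](C)(O[Si](C)(C)C(C)(C)C)CCO[Si](C)(C)C(C)(C)C)[C@@]1(C)CCCC(O[Si](C)(C)C(C)(C)C)=C1
F4 | step 10 | primary C6 alcohol from F3 | OCCC(O[Si](CC)(CC)CC)C(CC[C@@](C)(O[Si](C)(C)C(C)(C)C)CCO[Si](C)(C)C(C)(C)C)[C@@]1(C)CCCC(O[Si](C)(C)C(C)(C)C)=C1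
F5 | step 10 | C6 iodide from F4 | ICCC(O[Si](CC)(CC)CC)C(CC[C@@](C)(O[Si](C)(C)C(C)(C)C)CCO[Si](C)(C)C(C)(C)C)[C@@]1(C)CCCC(O[Si](C)(C)C(C)(C)C)=C1
F6 | step 10 | (13R)-8-(TES-oxy)-13,15-bis(TBS-oxy)-17,18,19-trinorlabdan-4-one (5α-H; C8 and C9 epimers) | CC[Si](CC)(CC)OC1CC[C@@H]2[C@](C)(CCCC2=O)C1CC[C@@](C)(O[Si](C)(C)C(C)(C)C)CCO[Si](C)(C)C(C)(C)C
F7 | step 10 | C3=C4 enol triflate of F6 | CC[Si](CC)(CC)OC1CC[C@@H]2[C@](C)(CCC=C2OS(=O)(=O)C(F)(F)F)C1CC[C@@](C)(O[Si](C)(C)C(C)(C)C)CCO[Si](C)(C)C(C)(C)C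
F8 | step 10 | TMSE (13R)-8-(TES-oxy)-13,15-bis(TBS-oxy)-17,18-dinorlabd-3-en-19-oate | CC[Si](CC)(CC)OC1CC[C@@H]2[C@](C)(CCC=C2C(=O)OCC[Si](C)(C)C)C1CC[C@@](C)(O[Si](C)(C)C(C)(C)C)CCO[Si](C)(C)C(C)(C)C
F9 | step 10 | TMSE (13R)-8-(TES-oxy)-13,15-bis(TBS-oxy)-17-norlabdan-19-oate | CC[Si](CC)(CC)OC1CC[C@@H]2[C@](C)(CCC[C@]2(C)C(=O)OCC[Si](C)(C)C)C1CC[C@@](C)(O[Si](C)(C)C(C)(C)C)CCO[Si](C)(C)C(C)(C)C
F10 | step 10 | TMSE (13R)-8-hydroxy-13,15-bis(TBS-oxy)-17-norlabdan-19-oate | OC1CC[C@@H]2[C@](C)(CCC[C@]2(C)C(=O)OCC[Si](C)(C)C)C1CC[C@@](C)(O[Si](C)(C)C(C)(C)C)CCO[Si](C)(C)C(C)(C)C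
F11 | step 13 | TMSE (13R)-8,13,15-tris(TBS-oxy)-17,18-dinorlabd-7-en-19-oate (C4 epimers) | CC(C)(C)[Si](C)(C)OC1=CC[C@@H]2[C@](C)(CCCC2C(=O)OCC[Si](C)(C)C)C1CC[C@@](C)(O[Si](C)(C)C(C)(C)C)CCO[Si](C)(C)C(C)(C)C
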